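(The earlier runs and the new flask were computed with constants of no real substance, noise included.)

Count the nucleophile.

| flask | electrophile | nucleophile | solid base | remark | time |
|---|---|---|---|---|---|
| north-west | 0.72 M | 0.80 equiv | 0.30 equiv | the very flask that is asked about, followed so far |  |
| flask | 0.72 M | 0.800 equiv | 0.300 equiv |  | 5.0 min |

- north-west (time / s: over-reaction product A / %, target / %, electrophile / %): 10.0: 0.4, 9.0, 90.7; 25.0: 1.3, 17.6, 82.2

(each reading ± 0.5 percentage points)

- solid base is a solid; its amount is given per volume of the solution
- the earlier runs were read with a standard deviation of 0.5 percentage points
- reactions considered so far: electrophile + nucleophile -> acid set free + target; nucleophile + acid set free <-> protonated nucleophile; acid set free + free base <-> salt of the base; solid base <-> free base; target -> over-reaction product A; target -> over-reaction product B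
- at the start none of the solid base is in solution

- the species in which most of what was charged as electrophile, at 5.0 min sits (target / over-reaction product A / electrophile)
- the largest share itself, whichever of these holds it, in percent of the electrophile charged

In the flask each turnover of electrophile with nucleophile gives target and sets one acid free, and I took that acid to sit on a second nucleophile, which as protonated nucleophile no longer reacts. The rate goes with the product of the two reacting concentrations, so the readings can test the cost per turnover. In the north-west run the electrophile fell by 9.30 % of its charge in the first 10.0 s and by 8.50 % in the next 15.0 s, so the rate dropped to 0.609 of its first value. Reckoned at the middle of each interval, a cost of one nucleophile gives 0.800 and a cost of two gives 0.678. The reading, with its scatter of 0.5 percentage points, stood closer to two.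

So I froze the cost at two. In the flask the nucleophile is the limiting reagent, and the electrophile left when free nucleophile is gone at that cost is one minus half the nucleophile equivalents: the stall level, 60.0 %. At the first rate that much conversion needed 43.0 s, and the rate falls as the reaction goes on, but 5.0 min is longer still, so I expected the flask to come near the stall in time. Acid taken up by dissolved solid base spares nucleophile, and with all of it working I reckoned the electrophile left in the flask at 45.0 %. I committed to a value between these two, with electrophile holding the most and what had reacted split between target and over-reaction product A.

The forecast gave electrophile at 55 %, within 47 % to 61 %, and said “Electrophile holds the largest share”.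

At 5.0 min the flask held electrophile 52.7 %, more than target 36.8 % or over-reaction product A 10.4 %.

    electrophile + nucleophile → acid set free + target (k = 0.0170 M⁻¹ s⁻¹)
    nucleophile + acid set free ⇌ protonated nucleophile, settled at all times (K = 50.0 M⁻¹)
    acid set free + free base ⇌ salt of the base (K = 1.50 M⁻¹, k = 0.280 M⁻¹ s⁻¹)
    solid base ⇌ free base, rate k4*(cs4 - [free base]) while solid is left; crystals form when [free base] > cs4 (solubility = 0.670 M, k = 0.00260 s⁻¹)
    target → over-reaction product A (k = 0.00110 s⁻¹)
    target → over-reaction product B (k = 2.90 × 10⁻⁶ s⁻¹)

The electrophile in the flask stood 7.3 points below the stall level, with nucleophile at 6.3 % of its charge, less than the electrophile's 53 %, and with the acid standing as 0.200 M of protonated nucleophile, 0.110 M of acid set free and 0.0304 M of salt of the base. The neighbour flask, charged with 2.00 equiv of nucleophile and read at the same time, has a stall level of 0 %, so two nucleophiles per turnover cover its electrophile. It kept 15 % of its nucleophile, and its electrophile stood at 10.5 %. Target held the most in that neighbour flask, 68.8 %.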